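**Retrosynthetic overview**

1. Target ⇒ C6–prenyl bond made last, at the only unsubstituted carbon of arene ring A of the 8-benzoyl-5,7-dihydroxy-4-phenylchromanone.
2. That ketone ⇒ C8–benzoyl bond by Friedel–Crafts acylation of (R)-5,7-dimethoxy-4-phenylchroman-2-one, then O-demethylation.
3. Key disconnection, C4–Ph: C4, normally the electrophilic Michael carbon of a coumarin, is used with reversed polarity as a chiral boron homoenolate and joined to electrophilic iodobenzene with retention.
4. The boron homoenolate ⇒ enantioselective copper-catalysed conjugate borylation of 5,7-dimethoxycoumarin, which sets C4.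
5. Ring order: no ring is built; arene ring A and lactone ring B come fused in the starting coumarin, and both phenyl rings are bought.

Assumption: 5,7-dimethoxycoumarin (citropten) is bought, and the enantiomer of QuinoxP* is chosen to give the (4S)-boronate.

**Step 1**
Reactants: 1 5,7-dimethoxycoumarin (5,7-dimethoxy-2H-chromen-2-one); 2 bis(pinacolato)diboron
Product: 3 (4S)-5,7-dimethoxy-4-(4,4,5,5-tetramethyl-1,3,2-dioxaborolan-2-yl)chroman-2-one
Conditions: B2pin2 (1.2 equiv), CuCl (5 mol%), NaOtBu (7 mol%), QuinoxP* (6 mol%, enantiomer that gives (4S)-3), t-BuOH (2 equiv), THF, rt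
Reagents that add atoms: bis(pinacolato)diboron, CC1(C)OB(OC1(C)C)B1OC(C)(C)C(C)(C)O1
Why: Asymmetric copper-catalysed conjugate borylation: the phosphine-bound Cu–Bpin species adds boron to the Michael carbon C4 of the unsaturated lactone on the face selected by the C2-symmetric ligand and t-BuOH (chosen over MeOH so that the aryl lactone is not opened) protonates the copper enolate, so that C4 becomes a configurationally stable (S)-boronate, the homoenolate equivalent of the dihydrocoumarin.

**Step 2**
Reactants: 3 (4S)-5,7-dimethoxy-4-(pinacolboryl)chroman-2-one; 4 iodobenzene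
Product: 5 (4R)-5,7-dimethoxy-4-phenylchroman-2-one
Conditions: PhI (1.5 equiv), Pd2(dba)3 (4 mol%), PPh3 (64 mol%), Ag2O (1.5 equiv), DME, 85 °C
Reagents that add atoms: iodobenzene, Ic1ccccc1
Why: Stereoretentive Suzuki–Miyaura coupling of a secondary benzylic boronic ester (Ag2O-assisted transmetalation to PhPdI with retention, a large excess of PPh3 to hold back β-hydride elimination to the coumarin): C4, normally the electrophilic β-carbon, reacts as a nucleophile with the electrophilic ipso carbon of iodobenzene, and phenyl takes the place of boron with unchanged geometry, which is named (R) only because phenyl outranks C3 whereas boron did not.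

**Step 3**
Reactants: 5 (4R)-5,7-dimethoxy-4-phenylchroman-2-one; 6 benzoyl chloride
Product: 8 (4R)-8-benzoyl-5,7-dihydroxy-4-phenylchroman-2-one, via dimethoxy ketone 7 (not isolated)
Conditions: BzCl (1.1 equiv), AlCl3 (2 equiv), CH2Cl2, 0 °C to rt; then BBr3 (5 equiv), −78 to 0 °C; H2O
Reagents that add atoms: benzoyl chloride, O=C(Cl)c1ccccc1
Why: Friedel–Crafts acylation followed by Lewis-acid ether cleavage: the benzoyl cation should attack C8 (para to 5-OMe, ortho to 7-OMe) and not C6, which is wedged between two methoxy groups as in orcinol dimethyl ether, and BBr3 then removes both O-methyl groups through aryloxyborane intermediates while the aryl lactone and the C4 centre stay untouched at low temperature.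

**Step 4**
Reactants: 8 (4R)-8-benzoyl-5,7-dihydroxy-4-phenylchroman-2-one; 9 2-methylbut-3-en-2-ol
Product: 10 (4R)-8-benzoyl-5,7-dihydroxy-6-(3-methylbut-2-en-1-yl)-4-phenylchroman-2-one
Conditions: 2-methylbut-3-en-2-ol (2 equiv), BF3·OEt2 (0.3 equiv), 1,4-dioxane, rt
Reagents that add atoms: 2-methylbut-3-en-2-ol, CC(C)(O)C=C
Why: Acid-catalysed nuclear prenylation (Friedel–Crafts alkylation by the dimethylallyl cation generated from the tertiary allylic alcohol) at C6, the only free ring carbon and ortho to both phenols, under non-hydrolytic conditions that leave the lactone closed and therefore keep both its regiochemistry and the (R)-centre intact.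

**Compound list**

1 | 5,7-dimethoxycoumarin (5,7-dimethoxy-2H-chromen-2-one) | COc1cc(OC)c2C=CC(=O)Oc2c1 | starting material
2 | bis(pinacolato)diboron | CC1(C)OB(OC1(C)C)B1OC(C)(C)C(C)(C)O1 | starting material
3 | (4S)-5,7-dimethoxy-4-(4,4,5,5-tetramethyl-1,3,2-dioxaborolan-2-yl)chroman-2-one | COc1cc(OC)cc2c1[C@@H](B1OC(C)(C)C(C)(C)O1)CC(=O)O2 | intermediate
4 | iodobenzene | Ic1ccccc1 | starting material
5 | (4R)-5,7-dimethoxy-4-phenylchroman-2-one | COc1cc(OC)cc2c1[C@@H](c1ccccc1)CC(=O)O2 | intermediate
6 | benzoyl chloride | O=C(Cl)c1ccccc1 | starting material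
7 | (4R)-8-benzoyl-5,7-dimethoxy-4-phenylchroman-2-one | COc1cc(OC)c(C(=O)c2ccccc2)c2c1[C@@H](c1ccccc1)CC(=O)O2 | intermediate
8 | (4R)-8-benzoyl-5,7-dihydroxy-4-phenylchroman-2-one | Oc1cc(O)c(C(=O)c2ccccc2)c2c1[C@@H](c1ccccc1)CC(=O)O2 | intermediate
9 | 2-methylbut-3-en-2-ol | CC(C)(O)C=C | starting material
10 | (4R)-8-benzoyl-5,7-dihydroxy-6-(3-methylbut-2-en-1-yl)-4-phenylchroman-2-one | CC(C)=CCc1c(O)c(C(=O)c2ccccc2)c2c(c1O)[C@@H](c1ccccc1)CC(=O)O2 | target

**Step count and risks**

Total step count: 4. Longest linear sequence: 4 (all reagents are bought).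

Steps most likely to fail:

Step 2 (the key coupling). The hindered secondary benzylic boronate may transmetalate slowly, and the alkylpalladium intermediate can lose hydride to give back coumarin 1 or erode the ee; any weakness of the step 1 borylation on this electron-rich coumarin shows up here as well. The fallback keeps the same polarity for the C4–Ph bond but replaces the boron homoenolate by a palladium homoenolate formed by C–H activation. It sets out from 1 and comes back at 5. Hydrogenation (H2, Pd/C, EtOAc) gives 5,7-dimethoxychroman-2-one F1. AlMe3-mediated aminolysis with quinolin-8-amine opens it to 3-(2-hydroxy-4,6-dimethoxyphenyl)-N-(quinolin-8-yl)propanamide F2. The amide-directed palladacycle at the benzylic carbon is then arylated enantioselectively with iodobenzene 4 (Pd(OAc)2, a BINOL-derived chiral phosphoric acid ligand, Ag2CO3, 110 °C) to give (3R)-3-(2-hydroxy-4,6-dimethoxyphenyl)-3-phenyl-N-(quinolin-8-yl)propanamide F3. TsOH in hot toluene closes the lactone onto the single free phenol, releases the auxiliary and gives 5.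

Step 3 (acylation and demethylation). The C8 preference rests on analogy, so a C6 isomer may form; the chiral lactone also meets two strong Lewis acids, which could cause ring-opening and reclosure on the other phenol or acylation of the 4-phenyl ring by the lactone. The fallback moves the acylation ahead of the stereocentre, onto the flat coumarin, where regioisomers can be separated and assigned before any chiral material is committed. It sets out from 1 and comes back at 7. Benzoyl chloride 6 with SnCl4 in CH2Cl2 gives 8-benzoyl-5,7-dimethoxy-2H-chromen-2-one F4. Conjugate borylation with 2 under the step 1 catalyst of the required handedness (the ketone makes the acceptor more electrophilic) gives (4S)-8-benzoyl-5,7-dimethoxy-4-(4,4,5,5-tetramethyl-1,3,2-dioxaborolan-2-yl)chroman-2-one F5. Coupling with iodobenzene 4 as in step 2 gives 7, which is then isolated and demethylated with BBr3 alone to 8.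

Step 4 (prenylation). Acid-catalysed prenylation of acylphloroglucinols is typically low-yielding, with cyclisation of the new prenyl group onto a neighbouring phenol (chroman formation) as the main loss. The fallback replaces direct C-alkylation by O-alkylation and sigmatropic transfer. It sets out from 8 and comes back at 10. Pd(PPh3)4-catalysed allylation with tert-butyl 2-methylbut-3-en-2-yl carbonate in THF at 0 °C puts a 1,1-dimethylallyl group on the unchelated 5-OH to give (4R)-8-benzoyl-7-hydroxy-5-[(2-methylbut-3-en-2-yl)oxy]-4-phenylchroman-2-one F6. Heating in toluene at 110 °C brings about the aromatic Claisen rearrangement to C6, the only free ortho position, which delivers the normal prenyl group and, after tautomerisation, 10.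

**Further compounds**

F1 | step 2 | 5,7-dimethoxychroman-2-one | COc1cc(OC)c2CCC(=O)Oc2c1
F2 | step 2 | 3-(2-hydroxy-4,6-dimethoxyphenyl)-N-(quinolin-8-yl)propanamide | COc1cc(O)c(CCC(=O)Nc2cccc3cccnc23)c(OC)c1
F3 | step 2 | (3R)-3-(2-hydroxy-4,6-dimethoxyphenyl)-3-phenyl-N-(quinolin-8-yl)propanamide | COc1cc(O)c([C@H](CC(=O)Nc2cccc3cccnc23)c2ccccc2)c(OC)c1
F4 | step 3 | 8-benzoyl-5,7-dimethoxy-2H-chromen-2-one | COc1cc(OC)c2C=CC(=O)Oc2c1C(=O)c1ccccc1
F5 | step 3 | (4S)-8-benzoyl-5,7-dimethoxy-4-(4,4,5,5-tetramethyl-1,3,2-dioxaborolan-2-yl)chroman-2-one | COc1cc(OC)c(C(=O)c2ccccc2)c2c1[C@@H](B1OC(C)(C)C(C)(C)O1)CC(=O)O2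
F6 | step 4 | (4R)-8-benzoyl-7-hydroxy-5-[(2-methylbut-3-en-2-yl)oxy]-4-phenylchroman-2-one | C=CC(C)(C)Oc1cc(O)c(C(=O)c2ccccc2)c2c1[C@@H](c1ccccc1)CC(=O)O2
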